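A loss of Z whose fraction per minute grew in step with the charge cannot give these runs. In the autumn and winter runs, charged at 13 mM and 30 mM, Z stands at 31.7% and 30.2% of its charge at 30.0 min, 1.5 percentage points apart, with a scatter of 1 point on each reading. Equal percentages are the zero of my scale, and at these last readings the two runs sit on it to about that scatter.

| flask | Z | remark | time |
|---|---|---|---|
| autumn | 13 mM | run made earlier |  |
| winter | 30 mM | run made earlier |  |
| flask | 20 mM |  | 25 min |

| run | time / min | D / % | Z / % |
|---|---|---|---|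
| autumn | 8.00 | 19.8 | 72.8 |
| autumn | 15.0 | 30.0 | 56.2 |
| autumn | 25.0 | 42.3 | 39.6 |
| autumn | 30.0 | 44.9 | 31.7 |
| winter | 2.50 | 9.0 | 90.7 |
| winter | 6.00 | 15.3 | 77.3 |
| winter | 12.0 | 25.5 | 63.2 |
| winter | 30.0 | 46.2 | 30.2 |

(each reading ± 1 percentage point)

* concentration of D at 25 min, in mM
* concentration of Z at 25 min, in mM

So I carry one number from the two last readings:

loss constant = ln(charge ÷ Z left) ÷ time, averaged = 0.0391 min⁻¹

This is the apparent first-order constant, the fraction of the Z present lost per minute.

My ladder starts at 2.50 min in the winter run, where D and Z still sum to 99.7%. Next comes the half-life of Z, 17.7 min, shorter than the asked 25 min. Slower is the share missing from D and Z together, 23.4% at 30.0 min in the autumn run, which taken as steady is a pace of one charge per 128 min. For this flask I reckon: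

Z = 7.52 mM

D = 8.23 mM, taking D's share of the Z used from the same readings

The forecast, which says “the loss of Z looks first order”, gives 8.3 mM of D (7.9 mM to 8.7 mM) and 7.7 mM of Z (7.3 mM to 8.1 mM), a little above my two figures.

The flask gives 8.18 mM of D and 7.70 mM of Z, both inside the forecast's ranges.

    D ⇌ X (K = 0.110, k = 0.00120 s⁻¹)
    Z → D (k = 6.00 × 10⁻⁴ s⁻¹)
    E → X (k = 0.00190 s⁻¹)
    Z ⇌ E (K = 0.0170, k = 0.150 s⁻¹)
    D ⇌ Q (K = 0.430, k = 0.00140 s⁻¹)
    2 E → L (k = 0.410 M⁻¹ s⁻¹)

My 7.52 mM of Z lies 0.180 mM below the flask's value. Carried to the same flask left until 40 min, the constant gives 4.19 mM of Z, and that flask holds 4.40 mM.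

(The readings are simulated with made-up constants; the scatter is artificial.)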